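## Retrosynthetic overview

1. The C8 ester (Yamaguchi, (S)-2-methylglycidic acid), the C13 acetate and C13 itself (Stille coupling at C11–Br) go on last; the 5E enol-lactone alkene comes from E1cB loss of a C5 silyl ether inside the closed ring.
2. The ten-membered carbocycle (nine-membered oxacycle O/C4–C10/C1) is closed at C7–C8 by an intramolecular Nozaki–Hiyama–Kishi reaction between a β-bromobutenolide and a C8 aldehyde on the two cis arms of the oxolane; C5–C6 comes from a vinylogous Mukaiyama aldol of an oxolane-2-carbaldehyde with 3,4-dibromofuran-2(5H)-one.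
3. The oxolane O/C1/C2/C3/C4 with the C1, C4 and C10 centres comes from one Lewis-acid cascade on an acyclic geraniol-derived bis-epoxide: the oxirane O/C1/C10 grows by two atoms into the oxolane through a 1-oxoniabicyclo[3.1.0]hexane (epoxonium) ion, and a tert-butyl carbonate on O9 closes on C10 as a temporary dioxolanone.
4. Enabling feature: the ring oxygen is flanked on both sides by methyl-bearing 1,2-dioxygenated pairs, O–C4(CH3)/C5 and O–C1/C10(CH3)–OH, held apart by the C2–C3 ethano bridge. This is the imprint of the 2,3- and 6,7-epoxides of a geranyl chain, and C9 is the (E)-methyl group of geraniol.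
5. Ring order: two oxiranes → oxolane (plus dioxolanone, removed) → butenolide attached → medium ring → alkylidene butenolide.

Key step: step 6

Numbering used in the text (target frame, also for acyclic precursors): C1 oxolane CH, C2/C3 oxolane CH2, C4 oxolane C(CH3) (CH3 = C15), C5 =CH, C6 lactone C–O, C7/C11 butenolide C=C, C8 CH–O, C9 CH2, C10 C(CH3)OH (CH3 = C14), C12 C=O, C13 CH2OAc.

Remark on the chemistry: the two centres created in step 13 (C5, C6) are carried as a mixture of diastereomers, because both become sp2 in step 16.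

## Route

Step 1
Reactants: 1 geraniol
Product: 2 (2S,3S)-2,3-epoxygeraniol
Conditions: Ti(OiPr)4 (5 mol%), L-(+)-diethyl tartrate (6 mol%), tBuOOH, 4 Å molecular sieves, CH2Cl2, −20 °C
Reagents that add atoms: tert-butyl hydroperoxide, CC(C)(C)OO
Why: Sharpless asymmetric epoxidation touches only the allylic-alcohol alkene and, with the L-(+)-tartrate, should set the (2S,3S) configuration (later C5 and C4) under reagent control.

Step 2
Reactants: 2 (2S,3S)-2,3-epoxygeraniol
Product: 3 TBDPS ether of 2
Conditions: TBDPSCl, imidazole, DMF, 0 °C → rt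
Reagents that add atoms: tert-butyl(chloro)diphenylsilane, CC(C)(C)[Si](Cl)(c1ccccc1)c1ccccc1
Why: Routine silylation of the primary alcohol gives a bulky, weakly basic ether oxygen that cannot take part as a neighbouring group in the Lewis-acid step.

Step 3
Reactants: 3 TBDPS ether of 2
Product: 4 (E)-allylic alcohol (C9–OH)
Conditions: SeO2 (0.3 equiv), tBuOOH, CH2Cl2, 0 °C → rt
Reagents that add atoms: tert-butyl hydroperoxide, CC(C)(C)OO; selenium dioxide (catalytic oxygen carrier), O=[Se]=O
Why: Riley allylic oxidation (ene reaction, then [2,3]-shift) is selective for the (E)-methyl group of a trisubstituted alkene, so the new CH2OH (C9) should stand trans to the chain.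

Step 4
Reactants: 4 (E)-allylic alcohol
Product: 5 (2S,3S,6S,7S)-bis-epoxy alcohol
Conditions: Ti(OiPr)4 (10 mol%), L-(+)-diethyl tartrate (12 mol%), tBuOOH, 4 Å molecular sieves, CH2Cl2, −20 °C
Reagents that add atoms: tert-butyl hydroperoxide, CC(C)(C)OO
Why: A second Sharpless asymmetric epoxidation with the same L-(+)-tartrate should give the (S,S)-oxirane at C10/C1 under reagent control, the remote first oxirane having no say.

Step 5
Reactants: 5 bis-epoxy alcohol
Product: 6 bis-epoxy tert-butyl carbonate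
Conditions: Boc2O, DMAP (10 mol%), MeCN, 0 °C → rt
Reagents that add atoms: di-tert-butyl dicarbonate, CC(C)(C)OC(=O)OC(=O)OC(C)(C)C
Why: DMAP-catalysed acylation of the primary alcohol installs the carbonate that will end the cascade as an internal oxygen nucleophile next to C10.

Step 6
Reactants: 6 bis-epoxy tert-butyl carbonate
Product: 8 oxolane cyclic carbonate with free C5–OH, via epoxonium ion 7 (not isolated)
Conditions: BF3·OEt2 (0.5 equiv), CH2Cl2, −78 → −40 °C; then aq. NaHCO3
Reagents that add atoms: none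
Why: BF3 activates the more basic 4,5-oxirane (the C1/C10 oxirane is deactivated by the carbonate-bearing CH2), and the oxygen of the C1/C10 oxirane attacks the tertiary C4 from the rear to give the bicyclic epoxonium ion 7, in which the three-membered ring O/C1/C10 is already part of the five-membered ring O/C1/C2/C3/C4; the carbonyl oxygen of the tert-butyl carbonate then opens 7 at the tertiary C10, the O–C10 bond is lost and isobutene is expelled, so the oxirane has expanded by two atoms (C10 out; C2, C3, C4 in) to the oxolane. The closest known reaction type is the BF3-promoted, tert-butyl-carbonate-terminated epoxide-opening cascade of 1,5-bis-epoxides from polyprenols, which runs through the same epoxonium ions. Both closures are 5-exo-tet: the oxolane by attack of the epoxide oxygen on C4, the 1,3-dioxolan-2-one by attack of the carbonyl oxygen on C10. Each centre is fixed by a stereospecific event on a Sharpless-derived centre: C4 is inverted (S to R), C1 keeps its C–O bond (S), C10 is inverted (S to R), and the cis relation of the C5 and C10 arms on the oxolane follows from these three. The step needs regioselectivity (attack at C4 and C10, not at C5 and C1) and direction (C4 end first), which the substrate secures because both wanted attacks are at once Markovnikov and 5-exo and the only internal terminator sits on O9; if the carbonate should open the C1/C10 oxirane first, the C1 oxygen it leaves behind closes on C4 to the same oxolane with the same three configurations.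

Step 7
Reactants: 8 oxolane cyclic carbonate
Product: 9 C5,C9,C10-triol (C6–OTBDPS)
Conditions: K2CO3 (0.2 equiv), MeOH, 0 °C → rt
Reagents that add atoms: none
Why: Base-catalysed transesterification removes the cyclic carbonate as dimethyl carbonate without touching the silyl ether or any stereocentre.

Step 8
Reactants: 9 triol
Product: 11 terminal C9/C10 epoxide, via primary tosylate 10 (not isolated)
Conditions: TsCl, Et3N, Bu2SnO (5 mol%), CH2Cl2, 0 °C → rt; then K2CO3, MeOH, rt
Reagents that add atoms: none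
Why: Tin-acetal-catalysed sulfonylation picks the primary hydroxyl of the 1,2-diol, and Williamson closure by the tertiary C10 oxygen displaces tosylate at C9, so C10 keeps its configuration because its C–O bond is never broken.

Step 9
Reactants: 11 terminal epoxide
Product: 12 homoallylic tertiary alcohol (C8=CH2 vinyl group on C9)
Conditions: CH2=CHMgBr (3 equiv), CuI (10 mol%), THF, −40 → 0 °C; aq. NH4Cl
Reagents that add atoms: vinylmagnesium bromide, C=C[Mg]Br
Why: Copper-catalysed Grignard opening of a 2,2-disubstituted oxirane occurs by SN2 at the CH2 carbon, which brings in C8 as a masked aldehyde and frees the C10 hydroxyl with its configuration intact.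

Step 10
Reactants: 12 homoallylic tertiary alcohol
Product: 14 C5,C6-diacetate with free C10–OH, via triol 13 (not isolated)
Conditions: TBAF, THF, 0 °C → rt; then Ac2O, pyridine, DMAP (5 mol%), 0 °C
Reagents that add atoms: acetic anhydride, CC(=O)OC(C)=O
Why: Fluoride removes the silyl ether and acetylation then distinguishes the primary and secondary hydroxyls from the tertiary C10 hydroxyl, which is too hindered to react under these conditions.

Step 11
Reactants: 14 diacetate
Product: 15 C10 triethylsilyl ether diacetate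
Conditions: TESOTf, 2,6-lutidine, CH2Cl2, −78 → 0 °C
Reagents that add atoms: triethylsilyl trifluoromethanesulfonate, CC[Si](CC)(CC)OS(=O)(=O)C(F)(F)F
Why: A silyl triflate silylates the tertiary alcohol; this ether keeps O10 from forming a bicyclic lactol with the cis-disposed C5 aldehyde made next.

Step 12
Reactants: 15 C10 silyl ether diacetate
Product: 17 oxolane-2-carbaldehyde (C5 aldehyde), via diol 16 (not isolated)
Conditions: K2CO3 (cat.), MeOH, 0 °C; then NaIO4, aq. pH 7 buffer, 0 °C → rt
Reagents that add atoms: none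
Why: Methanolysis of the two acetates followed by Malaprade glycol cleavage excises C6 as formaldehyde and leaves a non-enolisable aldehyde on the quaternary C4, whose configuration therefore cannot be lost.

Step 13
Reactants: 17 oxolane-2-carbaldehyde; 18 3,4-dibromofuran-2(5H)-one
Product: 20 vinylogous aldol adduct (C5–OSiEt3, C6–H, dibromobutenolide), via silyloxyfuran 19 (not isolated)
Conditions: TESOTf (2.2 equiv), iPr2NEt (3 equiv), CH2Cl2, −78 → −20 °C
Reagents that add atoms: triethylsilyl trifluoromethanesulfonate, CC[Si](CC)(CC)OS(=O)(=O)C(F)(F)F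
Why: TESOTf and iPr2NEt turn 18 into silyloxyfuran 19, which adds through its free C5 position (the α-carbon is blocked by bromine) to the silyl-activated aldehyde in a vinylogous Mukaiyama aldol with the silyl group ending on O5; the new C5 and C6 centres arise from an open transition state without deliberate control and are both removed in step 16.

Step 14
Reactants: 20 vinylogous aldol adduct
Product: 22 C8 aldehyde, via ozonide 21 (not isolated)
Conditions: O3, CH2Cl2, −78 °C; then PPh3, −78 °C → rt
Reagents that add atoms: ozone, [O-][O+]=O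
Why: Ozonolysis with reductive work-up cleaves the monosubstituted terminal alkene, while the tetrasubstituted, doubly brominated and electron-poor butenolide alkene is inert to ozone at −78 °C.

Step 15
Reactants: 22 C8 aldehyde
Product: 23 macrocyclic C8 carbinol (11-oxabicyclo[6.2.1]undecane fused to the bromobutenolide)
Conditions: CrCl2 (8 equiv), NiCl2 (2 mol%), DMSO/THF, rt, 0.002 M, slow addition of 22
Reagents that add atoms: none
Why: In this Nozaki–Hiyama–Kishi closure zerovalent nickel inserts into the vinylogous acyl bromide C7–Br (the α-bromo-enoate C11–Br is much less reactive), the vinyl group passes to chromium and adds to the C8 aldehyde, a ring closure with close precedent for nine-membered ethers bridged by a 2,5-cis-oxolane; the C8 carbinol should be set by the conformation of the forming ring, the 8S epimer drawn being the one needed and to be confirmed at this stage.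

Step 16
Reactants: 23 macrocyclic C8 carbinol
Product: 24 (5E)-alkylidene bromobutenolide
Conditions: DBU (3 equiv), CH2Cl2, 0 °C → rt
Reagents that add atoms: none
Why: DBU removes the acidic γ-hydrogen at C6 and the dienolate expels the C5 silyloxy group (E1cB, the second stage of the known silyl-triflate aldol/DBU route to γ-alkylidene butenolides); all C5/C6 diastereomers converge, the nine-membered ring allows only the ring-cis (5E) alkene, and any lactone that has migrated to O8 re-equilibrates and is drained by this irreversible elimination.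

Step 17
Reactants: 24 (5E)-alkylidene bromobutenolide
Product: 25 C8,C10-diol
Conditions: HF·pyridine, pyridine, THF, 0 °C
Reagents that add atoms: none
Why: Buffered fluoride cleaves the tertiary triethylsilyl ether under conditions that the enol lactone and the allylic tertiary ether at C4 should tolerate.

Step 18
Reactants: 25 C8,C10-diol
Product: 26 C8,C10,C13-triol
Conditions: Bu3SnCH2OH (1.5 equiv), Pd(PPh3)4 (10 mol%), 1,4-dioxane, 80 °C
Reagents that add atoms: (tributylstannyl)methanol, CCCC[Sn](CCCC)(CCCC)CO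
Why: Stille coupling of the α-bromo enoate with the hydroxymethyl stannane brings in C13; it is run while O8 and O13 are free hydroxyls, so no allylic ester is present that zerovalent palladium could ionise.

Step 19
Reactants: 26 triol
Product: 27 C13 monoacetate
Conditions: Ac2O (1.1 equiv), 2,4,6-collidine, CH2Cl2, −20 °C
Reagents that add atoms: acetic anhydride, CC(=O)OC(C)=O
Why: With a weak hindered base at low temperature the primary allylic hydroxyl should be acetylated ahead of the hindered secondary C8 and tertiary C10 hydroxyls.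

Step 20
Reactants: 28 (R)-2-methylglycidol
Product: 29 (S)-2-methyloxirane-2-carboxylic acid
Conditions: TEMPO (10 mol%), PhI(OAc)2 (2.2 equiv), MeCN/H2O (pH 7), 0 °C → rt; used at once
Reagents that add atoms: water, O
Why: Oxoammonium oxidation takes the primary alcohol through the aldehyde hydrate to the acid without opening the oxirane; the stereocentre is untouched and only its descriptor changes from R to S.

Step 21
Reactants: 27 C13 monoacetate; 29 (S)-2-methyloxirane-2-carboxylic acid
Product: 31 target CNP0142137.1, via mixed anhydride 30 (not isolated)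
Conditions: 29, 2,4,6-trichlorobenzoyl chloride, Et3N, toluene, 0 °C; then 27, DMAP, toluene, rt
Reagents that add atoms: none
Why: Yamaguchi esterification through mixed anhydride 30 and DMAP acyl transfer acylates the only secondary hydroxyl (C8) with retention, the tertiary C10 hydroxyl being inert.

## Compound list

1 | geraniol, (2E)-3,7-dimethylocta-2,6-dien-1-ol | CC(C)=CCC/C(C)=C/CO | starting material
2 | [(2S,3S)-3-methyl-3-(4-methylpent-3-en-1-yl)oxiran-2-yl]methanol | OC[C@@H]1O[C@@]1(C)CCC=C(C)C | intermediate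
3 | tert-butyl{[(2S,3S)-3-methyl-3-(4-methylpent-3-en-1-yl)oxiran-2-yl]methoxy}diphenylsilane | CC(C)(C)[Si](c1ccccc1)(c1ccccc1)OC[C@@H]2O[C@@]2(C)CCC=C(C)C | intermediate
4 | (2E)-5-[(2S,3S)-3-({[tert-butyl(diphenyl)silyl]oxy}methyl)-2-methyloxiran-2-yl]-2-methylpent-2-en-1-ol | CC(C)(C)[Si](c1ccccc1)(c1ccccc1)OC[C@@H]2O[C@@]2(C)CC/C=C(\C)CO | intermediate
5 | [(2S,3S)-3-{2-[(2S,3S)-3-({[tert-butyl(diphenyl)silyl]oxy}methyl)-2-methyloxiran-2-yl]ethyl}-2-methyloxiran-2-yl]methanol | CC(C)(C)[Si](c1ccccc1)(c1ccccc1)OC[C@@H]2O[C@@]2(C)CC[C@@H]3O[C@@]3(C)CO | intermediate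
6 | tert-butyl [(2S,3S)-3-{2-[(2S,3S)-3-({[tert-butyl(diphenyl)silyl]oxy}methyl)-2-methyloxiran-2-yl]ethyl}-2-methyloxiran-2-yl]methyl carbonate | CC(C)(C)[Si](c1ccccc1)(c1ccccc1)OC[C@@H]2O[C@@]2(C)CC[C@@H]3O[C@@]3(C)COC(=O)OC(C)(C)C | intermediate
7 | BF3-bound bicyclic epoxonium ion: 1-oxoniabicyclo[3.1.0]hexane with C4 (R, CH3 and the CH(OBF3)CH2OTBDPS arm), C1 (S) and C10 (S, CH3 and CH2OBoc) on the oxonium oxygen | CC(C)(C)[Si](c1ccccc1)(c1ccccc1)OC[C@H](O[B-](F)(F)F)[C@@]2(C)CC[C@@H]3[O+]2[C@@]3(C)COC(=O)OC(C)(C)C | intermediate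
8 | (4R)-4-{(2S,5R)-5-[(1S)-2-{[tert-butyl(diphenyl)silyl]oxy}-1-hydroxyethyl]-5-methyloxolan-2-yl}-4-methyl-1,3-dioxolan-2-one | CC(C)(C)[Si](c1ccccc1)(c1ccccc1)OC[C@H](O)[C@@]2(C)CC[C@H](O2)[C@@]3(C)COC(=O)O3 | intermediate
9 | (2R)-2-{(2S,5R)-5-[(1S)-2-{[tert-butyl(diphenyl)silyl]oxy}-1-hydroxyethyl]-5-methyloxolan-2-yl}propane-1,2-diol | CC(C)(C)[Si](c1ccccc1)(c1ccccc1)OC[C@H](O)[C@@]2(C)CC[C@H](O2)[C@](C)(O)CO | intermediate
10 | (2R)-2-{(2S,5R)-5-[(1S)-2-{[tert-butyl(diphenyl)silyl]oxy}-1-hydroxyethyl]-5-methyloxolan-2-yl}-2-hydroxypropyl 4-methylbenzenesulfonate | CC(C)(C)[Si](c1ccccc1)(c1ccccc1)OC[C@H](O)[C@@]2(C)CC[C@H](O2)[C@](C)(O)COS(=O)(=O)c3ccc(C)cc3 | intermediate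
11 | (1S)-2-{[tert-butyl(diphenyl)silyl]oxy}-1-{(2R,5S)-2-methyl-5-[(2R)-2-methyloxiran-2-yl]oxolan-2-yl}ethan-1-ol | CC(C)(C)[Si](c1ccccc1)(c1ccccc1)OC[C@H](O)[C@@]2(C)CC[C@H](O2)[C@@]3(C)CO3 | intermediate
12 | (1S)-2-{[tert-butyl(diphenyl)silyl]oxy}-1-{(2R,5S)-5-[(2R)-2-hydroxypent-4-en-2-yl]-2-methyloxolan-2-yl}ethan-1-ol | CC(C)(C)[Si](c1ccccc1)(c1ccccc1)OC[C@H](O)[C@@]2(C)CC[C@H](O2)[C@](C)(O)CC=C | intermediate
13 | (1S)-1-{(2R,5S)-5-[(2R)-2-hydroxypent-4-en-2-yl]-2-methyloxolan-2-yl}ethane-1,2-diol | OC[C@H](O)[C@@]1(C)CC[C@H](O1)[C@](C)(O)CC=C | intermediate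
14 | (1S)-1-{(2R,5S)-5-[(2R)-2-hydroxypent-4-en-2-yl]-2-methyloxolan-2-yl}ethane-1,2-diyl diacetate | CC(=O)OC[C@H](OC(C)=O)[C@@]1(C)CC[C@H](O1)[C@](C)(O)CC=C | intermediate
15 | (1S)-1-{(2R,5S)-2-methyl-5-[(2R)-2-[(triethylsilyl)oxy]pent-4-en-2-yl]oxolan-2-yl}ethane-1,2-diyl diacetate | CC(=O)OC[C@H](OC(C)=O)[C@@]1(C)CC[C@H](O1)[C@](C)(O[Si](CC)(CC)CC)CC=C | intermediate
16 | (1S)-1-{(2R,5S)-2-methyl-5-[(2R)-2-[(triethylsilyl)oxy]pent-4-en-2-yl]oxolan-2-yl}ethane-1,2-diol | OC[C@H](O)[C@@]1(C)CC[C@H](O1)[C@](C)(O[Si](CC)(CC)CC)CC=C | intermediate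
17 | (2R,5S)-2-methyl-5-[(2R)-2-[(triethylsilyl)oxy]pent-4-en-2-yl]oxolane-2-carbaldehyde | O=C[C@@]1(C)CC[C@H](O1)[C@](C)(O[Si](CC)(CC)CC)CC=C | intermediate
18 | 3,4-dibromofuran-2(5H)-one | O=C1OCC(Br)=C1Br | starting material
19 | 3,4-dibromo-2-[(triethylsilyl)oxy]furan | CC[Si](CC)(CC)Oc1occ(Br)c1Br | intermediate
20 | 3,4-dibromo-5-{[(2R,5S)-2-methyl-5-{(2R)-2-[(triethylsilyl)oxy]pent-4-en-2-yl}oxolan-2-yl][(triethylsilyl)oxy]methyl}furan-2(5H)-one (mixture at C5 and C6) | O=C1OC(C(O[Si](CC)(CC)CC)[C@@]2(C)CC[C@H](O2)[C@](C)(O[Si](CC)(CC)CC)CC=C)C(Br)=C1Br | intermediate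
21 | ozonide of 20: the allyl CH=CH2 replaced by a 1,2,4-trioxolan-3-yl ring | O=C1OC(C(O[Si](CC)(CC)CC)[C@@]2(C)CC[C@H](O2)[C@](C)(O[Si](CC)(CC)CC)CC3OOCO3)C(Br)=C1Br | intermediate
22 | (3R)-3-{(2S,5R)-5-[(3,4-dibromo-5-oxo-2,5-dihydrofuran-2-yl)(triethylsilyloxy)methyl]-5-methyloxolan-2-yl}-3-[(triethylsilyl)oxy]butanal (mixture at C5 and C6) | O=C1OC(C(O[Si](CC)(CC)CC)[C@@]2(C)CC[C@H](O2)[C@](C)(O[Si](CC)(CC)CC)CC=O)C(Br)=C1Br | intermediate
23 | (1S,4R,8S,10R)-11-bromo-1,4-epoxy-8-hydroxy-5,10-bis[(triethylsilyl)oxy]-13-norgermacr-7(11)-en-12,6-olide (mixture at C5 and C6) | O=C1OC2C(O[Si](CC)(CC)CC)[C@@]3(C)CC[C@H](O3)[C@](C)(O[Si](CC)(CC)CC)C[C@H](O)C2=C1Br | intermediate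
24 | (1S,4R,5E,8S,10R)-11-bromo-1,4-epoxy-8-hydroxy-10-[(triethylsilyl)oxy]-13-norgermacra-5,7(11)-dien-12,6-olide | O=C1O/C2=C/[C@@]3(C)CC[C@H](O3)[C@](C)(O[Si](CC)(CC)CC)C[C@H](O)C2=C1Br | intermediate
25 | (1S,4R,5E,8S,10R)-11-bromo-1,4-epoxy-8,10-dihydroxy-13-norgermacra-5,7(11)-dien-12,6-olide | O=C1O/C2=C/[C@@]3(C)CC[C@H](O3)[C@](C)(O)C[C@H](O)C2=C1Br | intermediate
26 | (1S,4R,5E,8S,10R)-1,4-epoxy-8,10,13-trihydroxygermacra-5,7(11)-dien-12,6-olide | O=C1O/C2=C/[C@@]3(C)CC[C@H](O3)[C@](C)(O)C[C@H](O)C2=C1CO | intermediate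
27 | (1S,4R,5E,8S,10R)-13-acetoxy-1,4-epoxy-8,10-dihydroxygermacra-5,7(11)-dien-12,6-olide | O=C1O/C2=C/[C@@]3(C)CC[C@H](O3)[C@](C)(O)C[C@H](O)C2=C1COC(C)=O | intermediate
28 | (R)-2-methylglycidol, [(2R)-2-methyloxiran-2-yl]methanol | OC[C@]1(C)CO1 | starting material
29 | (2S)-2-methyloxirane-2-carboxylic acid | OC(=O)[C@]1(C)CO1 | intermediate
30 | (2S)-2-methyloxirane-2-carboxylic 2,4,6-trichlorobenzoic anhydride | O=C(OC(=O)[C@]1(C)CO1)c2c(Cl)cc(Cl)cc2Cl | intermediate
31 | (1S,4R,5E,8S,10R)-13-acetoxy-1,4-epoxy-10-hydroxy-8-{[(2S)-2-methyloxirane-2-carbonyl]oxy}germacra-5,7(11)-dien-12,6-olide (CNP0142137.1) | CC(=O)OCC1=C2/C(=C\[C@@]3(C)CC[C@H](O3)[C@](C)(O)C[C@@H]2OC(=O)[C@]2(C)CO2)OC1=O | target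

## Step count and risks

Total: 21 steps. Longest linear sequence: 20 steps (steps 1–19 and 21, from geraniol); the acid 29 takes one step (step 20).

**Risk 1, step 6 (cascade).** The Lewis acid may act out of sequence: hydride shift at an activated oxirane to a carbonyl compound, or opening of the epoxonium ion at C10 through an open cation, which would erode the inversion at C10. Fallback (direct hydroxy-epoxide cyclisation instead of the epoxonium route), setting out from 3 and returning at 9: aqueous acid (HClO4 cat., THF/H2O, 0 °C) should open the 2,3-oxirane of 3 at its tertiary carbon with inversion to the anti-diol F1. SeO2/tBuOOH then oxidises the (E)-methyl group to the allylic alcohol F2. Sharpless epoxidation with D-(−)-diethyl tartrate should give the (R,R)-epoxy alcohol F3, whose C1 is attacked 5-exo with inversion by the tertiary C4 hydroxyl, under the titanium conditions or on addition of camphorsulfonic acid. This gives triol 9, which enters step 8.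

**Risk 2, step 15 (medium-ring closure).** Closure of the ten-membered carbocycle may be outrun by intermolecular coupling or by reduction of the C–Br bond. Fallback (the two C–C bond formations in reverse order, ring closed at C5–C6), setting out from 17 and returning at 25: ozonolysis of 17 (O3; PPh3) gives the dialdehyde F4. A Nozaki–Hiyama–Kishi coupling with 18 (CrCl2, NiCl2 cat., a chiral sulfonamide ligand for reagent control at C8) should pick the unhindered C8 aldehyde over the neopentylic C5 aldehyde and give the carbinol F5. TESOTf/iPr2NEt at high dilution silylates O8, forms the silyloxyfuran and closes the ring by intramolecular vinylogous Mukaiyama aldol to the macrocyclic silyl aldol F6. DBU eliminates the C5 silyloxy group to the alkylidene butenolide F7, and HF·pyridine removes both silyl ethers to give 25, which enters step 18.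

**Risk 3, step 18 (C13 by Stille coupling).** Slow transmetalation of the sp3 stannane at the hindered, electron-poor C11–Br may let protodebromination and palladium-induced decomposition take over. Fallback (C13 brought in as carbon monoxide), setting out from 25 and returning at 26: reductive carbonylation of 25 (Pd(PPh3)4, CO 1 atm, Bu3SnH by slow addition, THF, 50 °C) should give the α-formyl butenolide F8, which may sit as its lactol with the C8 hydroxyl. Luche reduction (NaBH4, CeCl3·7H2O, MeOH, −40 °C) then gives triol 26, which enters step 19.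

## Further compounds

F1 | step 6 | (2S,3R)-1-{[tert-butyl(diphenyl)silyl]oxy}-3,7-dimethyloct-6-ene-2,3-diol | CC(C)(C)[Si](c1ccccc1)(c1ccccc1)OC[C@H](O)[C@](C)(O)CCC=C(C)C
F2 | step 6 | (2E,6R,7S)-8-{[tert-butyl(diphenyl)silyl]oxy}-2,6-dimethyloct-2-ene-1,6,7-triol | CC(C)(C)[Si](c1ccccc1)(c1ccccc1)OC[C@H](O)[C@](C)(O)CC/C=C(\C)CO
F3 | step 6 | (2S,3R)-1-{[tert-butyl(diphenyl)silyl]oxy}-5-[(2R,3R)-3-(hydroxymethyl)-3-methyloxiran-2-yl]-3-methylpentane-2,3-diol | CC(C)(C)[Si](c1ccccc1)(c1ccccc1)OC[C@H](O)[C@](C)(O)CC[C@H]2O[C@]2(C)CO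
F4 | step 15 | (2R,5S)-2-methyl-5-{(2R)-4-oxo-2-[(triethylsilyl)oxy]butan-2-yl}oxolane-2-carbaldehyde | O=C[C@@]1(C)CC[C@H](O1)[C@](C)(O[Si](CC)(CC)CC)CC=O
F5 | step 15 | (2R,5S)-5-{(2R,4S)-4-(4-bromo-5-oxo-2,5-dihydrofuran-3-yl)-4-hydroxy-2-[(triethylsilyl)oxy]butan-2-yl}-2-methyloxolane-2-carbaldehyde | O=C[C@@]1(C)CC[C@H](O1)[C@](C)(O[Si](CC)(CC)CC)C[C@H](O)C2=C(Br)C(=O)OC2
F6 | step 15 | (1S,4R,8S,10R)-11-bromo-1,4-epoxy-5,8,10-tris[(triethylsilyl)oxy]-13-norgermacr-7(11)-en-12,6-olide (mixture at C5 and C6) | O=C1OC2C(O[Si](CC)(CC)CC)[C@@]3(C)CC[C@H](O3)[C@](C)(O[Si](CC)(CC)CC)C[C@H](O[Si](CC)(CC)CC)C2=C1Br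
F7 | step 15 | (1S,4R,5E,8S,10R)-11-bromo-1,4-epoxy-8,10-bis[(triethylsilyl)oxy]-13-norgermacra-5,7(11)-dien-12,6-olide | O=C1O/C2=C/[C@@]3(C)CC[C@H](O3)[C@](C)(O[Si](CC)(CC)CC)C[C@H](O[Si](CC)(CC)CC)C2=C1Br
F8 | step 18 | (1S,4R,5E,8S,10R)-1,4-epoxy-8,10-dihydroxy-13-oxogermacra-5,7(11)-dien-12,6-olide | O=C1O/C2=C/[C@@]3(C)CC[C@H](O3)[C@](C)(O)C[C@H](O)C2=C1C=O
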